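**Strategy.** Everything rests on building ring A, the benzo ring of the coumarin, instead of buying it. C7–C8, C4a–C8a and C6–C7 are cut, which leads back to a β-methoxyvinyl ketene and (triisopropylsiloxy)acetylene. The feature exploited is the ring A oxygen pattern: C7–OH and O1 on C8a stand meta across C8–H, and the C6 methoxy sits beside the phenol. One photochemical–thermal operation (Wolff shift, [2+2] addition, four-electron opening, six-electron closure) installs this pattern with O1 silylated and C7–OH free. The precursor is an acyclic α-diazo β′-methoxy enone. Its diazo carbon, the future C4a, carries the CH2–CH(OAr)–CO2Me arm that becomes C4, C3 and C2. Desilylative lactonisation, dehydrogenation and MOM cleavage finish.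

Key step: step 10

**Remarks on the chemistry**
- The target is achiral. Every intermediate with the sp3 C–OAr carbon (future C3) is carried as a racemate, and those with a second, transient centre as diastereomer mixtures. The dehydrogenation erases the centre.
- Bond count of the key step: besides C7–C8, C4a–C8a and C6–C7, the Wolff shift also makes C4a–C5. The two bonds of the old carbonyl carbon (to C5 and to C4a) are given up. Four of the six ring A bonds are therefore new.
- Access to the precursor: adding the lithium dienolate of 4-methoxybut-3-en-2-one to a 2-aryloxyacrylate was set aside. The ester enolate so formed can reach the β-methoxy enone terminus through a six-membered transition state. It should therefore close by a second Michael addition and lose methoxide, a formal Diels–Alder reaction of a 2-oxidodiene. The enone is made instead by acylating a γ-zincio ester.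
- The lactone of umbelliferone serves as the built-in group that tells the two ring B oxygens apart. Its C3=C4 bond is reduced early so that no coumarin chromophore is present during irradiation.

**Step 1**
Reactants: 1 umbelliferone; 2 α-bromo-γ-butyrolactone
Product: 3 7-[(2-oxooxolan-3-yl)oxy]-2H-chromen-2-one (racemic)
Conditions: K2CO3, DMF, rt → 50 °C
Reagents that add atoms: none
Why: Williamson etherification, in which the only free phenol (the other ring B oxygen is locked in the lactone) displaces bromide at the activated α-carbon by SN2, creating the racemic C–OAr centre.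

**Step 2**
Reactants: 3 7-[(2-oxooxolan-3-yl)oxy]-2H-chromen-2-one
Product: 4 7-[(2-oxooxolan-3-yl)oxy]-3,4-dihydro-2H-chromen-2-one (racemic)
Conditions: H2 (1–3 atm), 10% Pd/C, EtOAc, rt
Reagents that add atoms: none
Why: Catalytic hydrogenation of the conjugated, disubstituted coumarin C3=C4 bond is routine and leaves the aryl ether and both lactones untouched.

**Step 3**
Reactants: 4 7-[(2-oxooxolan-3-yl)oxy]-3,4-dihydro-2H-chromen-2-one
Product: 5 methyl 4-bromo-2-[3-hydroxy-4-(3-methoxy-3-oxopropyl)phenoxy]butanoate (racemic)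
Conditions: dry HBr (saturated), MeOH, 0 °C → rt; NaHCO3 before concentration
Reagents that add atoms: methanol, CO; hydrogen bromide, Br
Why: Acid methanolysis opens the aryl ester of ring B, while bromide attacks the O–CH2 carbon of the protonated butyrolactone (SN2) and the acid released is esterified (Fischer), the classical conversion of a γ-lactone into a γ-bromo ester, so the former lactone oxygen emerges as the only free phenol.

**Step 4**
Reactants: 5 methyl 4-bromo-2-[3-hydroxy-4-(3-methoxy-3-oxopropyl)phenoxy]butanoate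
Product: 6 methyl 4-bromo-2-[4-(3-methoxy-3-oxopropyl)-3-(methoxymethoxy)phenoxy]butanoate (racemic)
Conditions: MOMCl, iPr2NEt, CH2Cl2, 0 °C → rt
Reagents that add atoms: chloromethyl methyl ether, COCCl
Why: Standard MOM ether formation on a phenol with a hindered amine base that is too weak to enolise the ester and trigger cyclopropane closure onto the primary bromide.

**Step 5**
Reactants: 7 methyl (E)-3-methoxyprop-2-enoate
Product: 8 (E)-3-methoxyprop-2-enoic acid
Conditions: NaOH, H2O/MeOH, rt; then cold aq. HCl to pH 2, 0 °C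
Reagents that add atoms: sodium hydroxide, [Na+].[OH-]
Why: Plain saponification, with a brief and cold acidification so that the enol ether is not hydrolysed and the E geometry is kept.

**Step 6**
Reactants: 8 (E)-3-methoxyprop-2-enoic acid
Product: 9 (E)-3-methoxyprop-2-enoyl chloride
Conditions: (COCl)2, DMF (cat.), CH2Cl2, 0 °C → rt; used directly
Reagents that add atoms: oxalyl chloride, O=C(Cl)C(=O)Cl
Why: Acid chloride formation through the catalytic Vilsmeier-type chloroiminium species runs under mild conditions that β-alkoxyacrylic acids tolerate.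

**Step 7**
Reactants: 6 methyl 4-bromo-2-[4-(3-methoxy-3-oxopropyl)-3-(methoxymethoxy)phenoxy]butanoate; 9 (E)-3-methoxyprop-2-enoyl chloride
Product: 11 methyl (E)-7-methoxy-2-[4-(3-methoxy-3-oxopropyl)-3-(methoxymethoxy)phenoxy]-5-oxohept-6-enoate (racemic), via alkylzinc bromide 10 (not isolated)
Conditions: Zn dust (activated with BrCH2CH2Br and Me3SiCl), LiCl, THF, 50 °C; then Pd(PPh3)4 (5 mol %), slow addition of 9, THF, 0 °C → rt
Reagents that add atoms: none
Why: LiCl-assisted zinc insertion gives a 4-zinciobutanoate of the stable, ester-tolerant kind, and Negishi acylation (zerovalent palladium inserts into the acyl chloride, then transmetalation and fast reductive elimination) forms C4–C5 without 1,4-attack on the β-methoxy enone, THF and chloride damping the Lewis acidity of divalent zinc toward the MOM acetal.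

**Step 8**
Reactants: 11 methyl (E)-7-methoxy-2-[4-(3-methoxy-3-oxopropyl)-3-(methoxymethoxy)phenoxy]-5-oxohept-6-enoate
Product: 13 methyl (E)-4-diazo-7-methoxy-2-[4-(3-methoxy-3-oxopropyl)-3-(methoxymethoxy)phenoxy]-5-oxohept-6-enoate (racemic), via trifluoroacetyl ketone 12 (not isolated)
Conditions: LiN(SiMe3)2 (1.1 equiv), THF, −78 °C; CF3CO2CH2CF3, −78 °C; cold 0.5 M HCl work-up; then MsN3, Et3N, H2O (1 equiv), MeCN, rt
Reagents that add atoms: methanesulfonyl azide, CS(=O)(=O)N=[N+]=[N-]
Why: Detrifluoroacetylative diazo transfer (Regitz type), in which the kinetic α′-enolate of the vinylogous ester is trifluoroacetylated at C4 and 12 takes the diazo group from MsN3 with loss of CF3CO, while any stray acylation at the tertiary C2–H gives a quaternary keto ester that cannot accept a diazo group and is cleaved back by Et3N/H2O.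

**Step 9**
Reactants: 14 acetylene; 15 triisopropylsilyl trifluoromethanesulfonate
Product: 18 (triisopropylsiloxy)acetylene, via lithium acetylide 16 (not isolated), via lithium ethynolate 17 (not isolated)
Conditions: 14 (excess), n-BuLi, THF, −78 °C; LiOOt-Bu (from t-BuOOH and LiN(SiMe3)2, THF, −78 °C), −78 → 0 °C; 15, −78 → 0 °C
Reagents that add atoms: tert-butyl hydroperoxide, CC(C)(C)OO
Why: Oxidation of a lithium acetylide with lithium tert-butyl peroxide gives the ynolate, which the hard and bulky silyl triflate takes on oxygen (the general route to triisopropylsiloxyalkynes), excess dissolved acetylene holding back disproportionation of 16.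

**Step 10**
Reactants: 13 methyl (E)-4-diazo-7-methoxy-2-[4-(3-methoxy-3-oxopropyl)-3-(methoxymethoxy)phenoxy]-5-oxohept-6-enoate; 18 (triisopropylsiloxy)acetylene
Product: 23 methyl 3-[4-hydroxy-5-methoxy-2-(triisopropylsiloxy)phenyl]-2-[4-(3-methoxy-3-oxopropyl)-3-(methoxymethoxy)phenoxy]propanoate (racemic), via vinylketene 19 (not isolated), via vinylcyclobutenone 20 (not isolated), via dienylketene 21 (not isolated), via cyclohexadienone 22 (not isolated)
Conditions: 18 (3 equiv), hν (300 nm, Pyrex), degassed ClCH2CH2Cl, rt; then 80 °C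
Reagents that add atoms: none
Why: Light expels N2 from 13 and the β-methoxyvinyl group moves from the carbonyl carbon to the diazo carbon (photochemical Wolff rearrangement, making C4a–C5) to give vinylketene 19, which 18 intercepts in a [2+2] cycloaddition (C7–C8 and C4a–C8a) to give 20. On heating, 20 opens in a conrotatory four-electron electrocyclic reaction (cleaving C4a–C7) to dienylketene 21, ring A is closed by a disrotatory six-electron electrocyclisation that joins C6 to C7, and enolisation of 22 delivers the phenol. This is the Danheiser benzannulation in its diazo ketone variant, established for diazo enones and siloxyalkynes as a route to resorcinol monosilyl ethers; the donor methoxy group at the ketene terminus is the untested variable. The only selectivity needed is the orientation of the [2+2] step, and the polarity of 18 secures it: its unsubstituted, nucleophilic carbon attacks the electrophilic ketene carbonyl carbon, so C8–H ends between C7–OH and C8a–OSi. No lasting stereocentre is created, since the quaternary carbon of 20 and C6 of 22 vanish on aromatisation and the racemic C–OAr centre is a spectator. Irradiation through Pyrex spares the aryl ether chromophore of ring B, and the excess of 18 favours capture of 19 over ketene dimerisation.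

**Step 11**
Reactants: 23 methyl 3-[4-hydroxy-5-methoxy-2-(triisopropylsiloxy)phenyl]-2-[4-(3-methoxy-3-oxopropyl)-3-(methoxymethoxy)phenoxy]propanoate
Product: 25 methyl 3-{4-[(7-hydroxy-6-methoxy-2-oxo-3,4-dihydro-2H-chromen-3-yl)oxy]-2-(methoxymethoxy)phenyl}propanoate (racemic), via free resorcinol 24 (not isolated)
Conditions: Bu4NF (1.1 equiv), 4 Å MS, THF, 0 °C → rt; then AcOH
Reagents that add atoms: none
Why: Fluoride cleaves the aryl silyl ether and the C8a phenoxide attacks the activated α-aryloxy methyl ester in a 6-exo-trig transesterification (desilylative lactonisation), the released methoxide being buffered by the C7 phenol and the methanol taken up by the sieves.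

**Step 12**
Reactants: 25 methyl 3-{4-[(7-hydroxy-6-methoxy-2-oxo-3,4-dihydro-2H-chromen-3-yl)oxy]-2-(methoxymethoxy)phenyl}propanoate
Product: 27 methyl 3-{4-[(7-hydroxy-6-methoxy-2-oxo-2H-chromen-3-yl)oxy]-2-(methoxymethoxy)phenyl}propanoate, via quinone methide 26 (not isolated)
Conditions: DDQ (1.1 equiv), 1,4-dioxane, rt → 50 °C
Reagents that add atoms: none
Why: Quinone dehydrogenation of a dihydrocoumarin, in which DDQ takes hydride from C4 (para to the free C7–OH) to give p-quinone methide 26, whose acidic C3–H is lost on tautomerisation to the aromatic coumarin, the protected ring B reacting more slowly at this temperature.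

**Step 13**
Reactants: 27 methyl 3-{4-[(7-hydroxy-6-methoxy-2-oxo-2H-chromen-3-yl)oxy]-2-(methoxymethoxy)phenyl}propanoate
Product: 28 methyl 3-{2-hydroxy-4-[(7-hydroxy-6-methoxy-2-oxo-2H-chromen-3-yl)oxy]phenyl}propanoate (target)
Conditions: HCl (1.25 M in MeOH), 0 °C → rt; NaHCO3 before concentration
Reagents that add atoms: none
Why: Acid-catalysed acetal exchange removes the MOM group, the coumarin lactone resists methanolysis because its cis-cinnamate would reclose, and the methanol solvent keeps the ring B hydroxy ester open and its ester as the methyl ester.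

**Compound list**
1 | umbelliferone (7-hydroxy-2H-chromen-2-one) | O=c1ccc2ccc(O)cc2o1 | starting material
2 | α-bromo-γ-butyrolactone (3-bromooxolan-2-one, racemic) | O=C1OCCC1Br | starting material
3 | 7-[(2-oxooxolan-3-yl)oxy]-2H-chromen-2-one (racemic) | O=C1OCCC1Oc1ccc2ccc(=O)oc2c1 | intermediate
4 | 7-[(2-oxooxolan-3-yl)oxy]-3,4-dihydro-2H-chromen-2-one (racemic) | O=C1CCc2ccc(OC3CCOC3=O)cc2O1 | intermediate
5 | methyl 4-bromo-2-[3-hydroxy-4-(3-methoxy-3-oxopropyl)phenoxy]butanoate (racemic) | COC(=O)CCc1ccc(OC(CCBr)C(=O)OC)cc1O | intermediate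
6 | methyl 4-bromo-2-[4-(3-methoxy-3-oxopropyl)-3-(methoxymethoxy)phenoxy]butanoate (racemic) | COC(=O)CCc1ccc(OC(CCBr)C(=O)OC)cc1OCOC | intermediate
7 | methyl (E)-3-methoxyprop-2-enoate | CO/C=C/C(=O)OC | starting material
8 | (E)-3-methoxyprop-2-enoic acid | CO/C=C/C(=O)O | intermediate
9 | (E)-3-methoxyprop-2-enoyl chloride | CO/C=C/C(=O)Cl | intermediate
10 | bromo{4-methoxy-3-[4-(3-methoxy-3-oxopropyl)-3-(methoxymethoxy)phenoxy]-4-oxobutyl}zinc (racemic) | Br[Zn]CCC(Oc1ccc(CCC(=O)OC)c(OCOC)c1)C(=O)OC | intermediate
11 | methyl (E)-7-methoxy-2-[4-(3-methoxy-3-oxopropyl)-3-(methoxymethoxy)phenoxy]-5-oxohept-6-enoate (racemic) | CO/C=C/C(=O)CCC(Oc1ccc(CCC(=O)OC)c(OCOC)c1)C(=O)OC | intermediate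
12 | methyl (E)-7-methoxy-2-[4-(3-methoxy-3-oxopropyl)-3-(methoxymethoxy)phenoxy]-5-oxo-4-(trifluoroacetyl)hept-6-enoate (diastereomer mixture) | CO/C=C/C(=O)C(C(=O)C(F)(F)F)CC(Oc1ccc(CCC(=O)OC)c(OCOC)c1)C(=O)OC | intermediate
13 | methyl (E)-4-diazo-7-methoxy-2-[4-(3-methoxy-3-oxopropyl)-3-(methoxymethoxy)phenoxy]-5-oxohept-6-enoate (racemic) | CO/C=C/C(=O)C(=[N+]=[N-])CC(Oc1ccc(CCC(=O)OC)c(OCOC)c1)C(=O)OC | intermediate
14 | acetylene | C#C | starting material
15 | triisopropylsilyl trifluoromethanesulfonate | CC(C)[Si](C(C)C)(C(C)C)OS(=O)(=O)C(F)(F)F | starting material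
16 | lithium acetylide | [Li]C#C | intermediate
17 | lithium ethynolate | [Li+].[O-]C#C | intermediate
18 | (triisopropylsiloxy)acetylene | C#CO[Si](C(C)C)(C(C)C)C(C)C | intermediate
19 | vinylketene: methyl (E)-4-carbonyl-6-methoxy-2-[4-(3-methoxy-3-oxopropyl)-3-(methoxymethoxy)phenoxy]hex-5-enoate (racemic) | CO/C=C/C(=C=O)CC(Oc1ccc(CCC(=O)OC)c(OCOC)c1)C(=O)OC | intermediate
20 | vinylcyclobutenone: methyl 3-{1-[(E)-2-methoxyethenyl]-4-oxo-2-(triisopropylsiloxy)cyclobut-2-en-1-yl}-2-[4-(3-methoxy-3-oxopropyl)-3-(methoxymethoxy)phenoxy]propanoate (diastereomer mixture) | CO/C=C/C1(CC(Oc2ccc(CCC(=O)OC)c(OCOC)c2)C(=O)OC)C(=O)C=C1O[Si](C(C)C)(C(C)C)C(C)C | intermediate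
21 | dienylketene from ring opening of 20, ketenyl and methoxyvinyl groups cis on the central double bond (racemic) | O=C=C/C(O[Si](C(C)C)(C(C)C)C(C)C)=C(\C=C\OC)CC(Oc1ccc(CCC(=O)OC)c(OCOC)c1)C(=O)OC | intermediate
22 | cyclohexadienone: methyl 3-[5-methoxy-4-oxo-2-(triisopropylsiloxy)cyclohexa-2,6-dien-1-yl]-2-[4-(3-methoxy-3-oxopropyl)-3-(methoxymethoxy)phenoxy]propanoate (diastereomer mixture) | COC1C=C(CC(Oc2ccc(CCC(=O)OC)c(OCOC)c2)C(=O)OC)C(O[Si](C(C)C)(C(C)C)C(C)C)=CC1=O | intermediate
23 | methyl 3-[4-hydroxy-5-methoxy-2-(triisopropylsiloxy)phenyl]-2-[4-(3-methoxy-3-oxopropyl)-3-(methoxymethoxy)phenoxy]propanoate (racemic) | COc1cc(CC(Oc2ccc(CCC(=O)OC)c(OCOC)c2)C(=O)OC)c(O[Si](C(C)C)(C(C)C)C(C)C)cc1O | intermediate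
24 | methyl 3-(2,4-dihydroxy-5-methoxyphenyl)-2-[4-(3-methoxy-3-oxopropyl)-3-(methoxymethoxy)phenoxy]propanoate (racemic) | COc1cc(CC(Oc2ccc(CCC(=O)OC)c(OCOC)c2)C(=O)OC)c(O)cc1O | intermediate
25 | methyl 3-{4-[(7-hydroxy-6-methoxy-2-oxo-3,4-dihydro-2H-chromen-3-yl)oxy]-2-(methoxymethoxy)phenyl}propanoate (racemic) | COC(=O)CCc1ccc(OC2Cc3cc(OC)c(O)cc3OC2=O)cc1OCOC | intermediate
26 | p-quinone methide: methyl 3-{4-[(6-methoxy-2,7-dioxo-3,7-dihydro-2H-chromen-3-yl)oxy]-2-(methoxymethoxy)phenyl}propanoate (racemic) | COC(=O)CCc1ccc(OC2C=C3C=C(OC)C(=O)C=C3OC2=O)cc1OCOC | intermediate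
27 | methyl 3-{4-[(7-hydroxy-6-methoxy-2-oxo-2H-chromen-3-yl)oxy]-2-(methoxymethoxy)phenyl}propanoate | COC(=O)CCc1ccc(Oc2cc3cc(OC)c(O)cc3oc2=O)cc1OCOC | intermediate
28 | methyl 3-{2-hydroxy-4-[(7-hydroxy-6-methoxy-2-oxo-2H-chromen-3-yl)oxy]phenyl}propanoate (CNP0259806.0) | COC(=O)CCc1ccc(Oc2cc3cc(OC)c(O)cc3oc2=O)cc1O | target

**Step count.** Total steps: 13. Longest linear sequence: 10 (steps 1–4, 7, 8, 10–13).

**Steps most likely to fail**

1. **Step 10.**
 - What may go wrong: a 1,2-hydrogen shift from the neighbouring CH2 may outrun the Wolff shift. Capture of the donor-substituted ketene by the alkyne may be slow, so that the ketene dimerises. Light absorption by products may stall the photolysis.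
 - Fallback (ring A from the aromatic pool, known chemistry): the fallback sets out from 1.
 - O-alkylation with ethyl bromoacetate (K2CO3, acetone) gives ethyl 2-[(2-oxo-2H-chromen-7-yl)oxy]acetate F1.
 - Saponification and acidification give 2-[(2-oxo-2H-chromen-7-yl)oxy]acetic acid F2.
 - Perkin–Oglialoro condensation with commercial 2,4-dihydroxy-5-methoxybenzaldehyde (Ac2O, Et3N, 120 °C) gives 6-methoxy-2-oxo-3-[(2-oxo-2H-chromen-7-yl)oxy]-2H-chromen-7-yl acetate F3.
 - Hydrogenation over Pd/C is stopped after one equivalent of H2. It should reduce the disubstituted C3=C4 bond of the ring B coumarin before the trisubstituted, oxygen-bearing one, giving 6-methoxy-2-oxo-3-[(2-oxo-3,4-dihydro-2H-chromen-7-yl)oxy]-2H-chromen-7-yl acetate F4.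
 - HCl in MeOH then cleaves the acetate and opens the dihydrocoumarin, and the fallback comes back to the route at 28.

2. **Step 9.**
 - What may go wrong: the monolithium acetylide may disproportionate on warming, and the unhindered ynolate may be silylated at carbon instead of oxygen.
 - Fallback (blocked alkyne terminus): the fallback sets out from 15.
 - Commercial trimethylsilylacetylene is lithiated and oxidised with LiOOt-Bu to lithium 2-(trimethylsilyl)ethynolate F5. Its carbon terminus is shielded, so 15 should react at oxygen to give 1-(trimethylsilyl)-2-(triisopropylsiloxy)acetylene F6.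
 - MeLi (THF, −78 → 0 °C) attacks the small silyl group and releases lithium (triisopropylsiloxy)acetylide F7.
 - Protonation with water comes back to the route at 18.

3. **Step 12.**
 - What may go wrong: the electron-rich guaiacol ring may be over-oxidised, the phenol may couple to the quinone, or hydride may be abstracted at the benzylic CH2 of ring B.
 - Fallback (polar α-functionalisation and elimination in place of hydride abstraction): the fallback sets out from 25.
 - Silylation (t-BuMe2SiCl, imidazole, DMF) gives the 7-O-tert-butyldimethylsilyl dihydrocoumarin F8.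
 - Selective deprotonation of the much more acidic lactone C3–H (LiN(SiMe3)2, THF, −78 °C) and trapping with PhSeBr give the 3-phenylselanyl lactone F9.
 - H2O2 (pyridine, CH2Cl2, 0 °C) gives the selenoxide F10, which undergoes syn elimination toward C4–H to give the 7-O-tert-butyldimethylsilyl coumarin F11.
 - Bu4NF/AcOH removes the silyl group, and the fallback comes back to the route at 27.

**Further compounds**
F1 | step 10 | ethyl 2-[(2-oxo-2H-chromen-7-yl)oxy]acetate | CCOC(=O)COc1ccc2ccc(=O)oc2c1
F2 | step 10 | 2-[(2-oxo-2H-chromen-7-yl)oxy]acetic acid | O=C(O)COc1ccc2ccc(=O)oc2c1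
F3 | step 10 | 6-methoxy-2-oxo-3-[(2-oxo-2H-chromen-7-yl)oxy]-2H-chromen-7-yl acetate | CC(=O)Oc1cc2oc(=O)c(Oc3ccc4ccc(=O)oc4c3)cc2cc1OC
F4 | step 10 | 6-methoxy-2-oxo-3-[(2-oxo-3,4-dihydro-2H-chromen-7-yl)oxy]-2H-chromen-7-yl acetate | CC(=O)Oc1cc2oc(=O)c(Oc3ccc4c(c3)OC(=O)CC4)cc2cc1OC
F5 | step 9 | lithium 2-(trimethylsilyl)ethynolate | [Li+].C[Si](C)(C)C#C[O-]
F6 | step 9 | 1-(trimethylsilyl)-2-(triisopropylsiloxy)acetylene | C[Si](C)(C)C#CO[Si](C(C)C)(C(C)C)C(C)C
F7 | step 9 | lithium (triisopropylsiloxy)acetylide | [Li]C#CO[Si](C(C)C)(C(C)C)C(C)C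
F8 | step 12 | methyl 3-{4-[(7-{[tert-butyl(dimethyl)silyl]oxy}-6-methoxy-2-oxo-3,4-dihydro-2H-chromen-3-yl)oxy]-2-(methoxymethoxy)phenyl}propanoate (racemic) | COC(=O)CCc1ccc(OC2Cc3cc(OC)c(O[Si](C)(C)C(C)(C)C)cc3OC2=O)cc1OCOC
F9 | step 12 | methyl 3-{4-[(7-{[tert-butyl(dimethyl)silyl]oxy}-6-methoxy-2-oxo-3-(phenylselanyl)-3,4-dihydro-2H-chromen-3-yl)oxy]-2-(methoxymethoxy)phenyl}propanoate (racemic) | COC(=O)CCc1ccc(OC2([Se]c4ccccc4)Cc3cc(OC)c(O[Si](C)(C)C(C)(C)C)cc3OC2=O)cc1OCOC
F10 | step 12 | selenoxide of F9 (diastereomer mixture) | COC(=O)CCc1ccc(OC2([Se](=O)c4ccccc4)Cc3cc(OC)c(O[Si](C)(C)C(C)(C)C)cc3OC2=O)cc1OCOC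
F11 | step 12 | methyl 3-{4-[(7-{[tert-butyl(dimethyl)silyl]oxy}-6-methoxy-2-oxo-2H-chromen-3-yl)oxy]-2-(methoxymethoxy)phenyl}propanoate | COC(=O)CCc1ccc(Oc2cc3cc(OC)c(O[Si](C)(C)C(C)(C)C)cc3oc2=O)cc1OCOC
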